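**Retrosynthetic overview**

1. The strategy rests on ring C of the target: C1 carries the ester carbonyl, C2 a hydroxyl, C4 a second oxygen and C6 a methyl group. This 2,4-dioxygenated 6-methylbenzoate pattern is what a vinylketene and a siloxyalkyne assemble; the target is disconnected to its O4-triisopropylsilyl ether and then to the same compound with an extra SiMe3 on C3.
2. That arene is disconnected to the A–B didepside diazoketone and a siloxyalkyne. A photo-Wolff shift (C5–C6), a [2+2] addition (C2–C3, C4–C5), 4π opening and 6π closure (C1–C2) build ring C on the finished didepside.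
3. The diazoketone comes from the corresponding methyl ketone by detrifluoroacetylative diazo transfer. The methyl ketone comes from the A–B phenol and (E)-3-methyl-4-oxopent-2-enoic acid, itself from butane-2,3-dione by Wittig olefination.
4. The A–B phenol is a depside ester of two 2-O-methylorsellinate units, both made from methyl orsellinate by 4-O-benzylation and 2-O-methylation.
5. Ring order: rings A and B are bought with methyl orsellinate, and ring C is the only ring formed, last. The siloxyalkyne is made in one operation from trimethylsilylacetylene and keeps its C-silyl group, because freeing the terminal alkyne would compete with loss of the O-silyl group; the SiMe3 is removed later from C3 of ring C by ipso-protonation.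

Key step: step 12

Remark: the target has no stereocentre, so no enantiomer has to be controlled; the only stereochemical element in the route is the E alkene of the pentenoate chain, which disappears on aromatisation. ArAB–O denotes the aryloxy residue of phenol 8 (8 bonded through its phenolic oxygen).

**Route**

Step 1
Reactants: 1 methyl orsellinate (methyl 2,4-dihydroxy-6-methylbenzoate)
Product: 2 methyl 4-(benzyloxy)-2-hydroxy-6-methylbenzoate
Conditions: BnBr (1.05 equiv), K2CO3, acetone, reflux
Reagents that add atoms: benzyl bromide, BrCc1ccccc1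
Why: Williamson etherification should take place at the 4-OH only, because the 2-OH is tied up in a hydrogen bond to the ester carbonyl and is the weaker nucleophile.

Step 2
Reactants: 2 methyl 4-(benzyloxy)-2-hydroxy-6-methylbenzoate
Product: 3 methyl 4-(benzyloxy)-2-methoxy-6-methylbenzoate
Conditions: MeI, K2CO3, DMF, 60 °C
Reagents that add atoms: iodomethane, CI
Why: Williamson O-methylation of the chelated phenol, the only acidic site left, under more forcing conditions in a dipolar aprotic solvent.

Step 3
Reactants: 3 methyl 4-(benzyloxy)-2-methoxy-6-methylbenzoate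
Product: 4 methyl 4-hydroxy-2-methoxy-6-methylbenzoate
Conditions: H2 (1 atm), 10% Pd/C, EtOAc–MeOH, rt
Reagents that add atoms: none
Why: Catalytic hydrogenolysis of the benzyl aryl ether frees the ring-A phenol and leaves the ester and methyl ether untouched.

Step 4
Reactants: 3 methyl 4-(benzyloxy)-2-methoxy-6-methylbenzoate
Product: 5 4-(benzyloxy)-2-methoxy-6-methylbenzoic acid
Conditions: KOH, DMSO–H2O (4:1), 100 °C; then aq. HCl
Reagents that add atoms: potassium hydroxide, [K+].[OH-]
Why: Saponification of the di-ortho-substituted benzoate needs poorly solvated hydroxide at high temperature, conditions under which the benzyl and methyl ethers are inert.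

Step 5
Reactants: 5 4-(benzyloxy)-2-methoxy-6-methylbenzoic acid; 4 methyl 4-hydroxy-2-methoxy-6-methylbenzoate
Product: 7 methyl 4-{[4-(benzyloxy)-2-methoxy-6-methylbenzoyl]oxy}-2-methoxy-6-methylbenzoate, via mixed trifluoroacetic anhydride 6 (not isolated)
Conditions: TFAA (3 equiv), toluene, rt
Reagents that add atoms: none
Why: Depside esterification through the mixed anhydride: the electron-rich, hindered aroyl group ionises towards a stabilised aroylium ion and is transferred to the unhindered phenol, whereas trifluoroacetylation of the phenol is reversible.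

Step 6
Reactants: 7 methyl 4-{[4-(benzyloxy)-2-methoxy-6-methylbenzoyl]oxy}-2-methoxy-6-methylbenzoate
Product: 8 A–B phenol, methyl 4-[(4-hydroxy-2-methoxy-6-methylbenzoyl)oxy]-2-methoxy-6-methylbenzoate
Conditions: H2 (1 atm), 10% Pd/C, EtOAc, rt
Reagents that add atoms: none
Why: Hydrogenolysis of the benzyl ether under neutral conditions leaves both aryl and methyl esters intact.

Step 7
Reactants: 9 butane-2,3-dione; 10 tert-butyl (triphenylphosphoranylidene)acetate
Product: 11 tert-butyl (E)-3-methyl-4-oxopent-2-enoate
Conditions: 9 (3 equiv), CH2Cl2, 0 °C to rt; chromatography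
Reagents that add atoms: none
Why: Wittig olefination of one carbonyl of the activated 1,2-diketone by the stabilised ylide, with excess dione to prevent double olefination; it should favour the E isomer (ester trans to acetyl), and any Z isomer is removed by chromatography.

Step 8
Reactants: 11 tert-butyl (E)-3-methyl-4-oxopent-2-enoate
Product: 12 (E)-3-methyl-4-oxopent-2-enoic acid
Conditions: TFA–CH2Cl2 (1:4), rt
Reagents that add atoms: none
Why: Acidolysis of the tert-butyl ester with loss of isobutene; the E acid cannot close to a hydroxybutenolide, so the geometry should be kept.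

Step 9
Reactants: 8 A–B phenol; 12 (E)-3-methyl-4-oxopent-2-enoic acid
Product: 14 ArAB (E)-3-methyl-4-oxopent-2-enoate, via O-acylisourea 13 (not isolated)
Conditions: DCC, DMAP (0.1 equiv), CH2Cl2, 0 °C to rt
Reagents that add atoms: none
Why: Steglich esterification of an unhindered unsaturated acid with the only free phenol of 8; DMAP acyl transfer outruns the O-to-N acyl shift, and the hindered depside ester is not touched.

Step 10
Reactants: 14 ArAB (E)-3-methyl-4-oxopent-2-enoate
Product: 17 ArAB (E)-5-diazo-3-methyl-4-oxopent-2-enoate, via lithium enolate 15 (not isolated), via trifluoroacetyl ketone 16 (not isolated)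
Conditions: 14 added to LiHMDS (1.1 equiv), THF, −78 °C; CF3CO2CH2CF3, −78 °C; aq. HCl work-up; then MsN3, Et3N, H2O (1 equiv), MeCN, rt
Reagents that add atoms: methanesulfonyl azide, CS(=O)(=O)N=[N+]=[N-]
Why: Regitz-type detrifluoroacetylative diazo transfer: kinetic deprotonation of the acetyl CH3, Claisen trifluoroacetylation and diazo transfer with loss of the trifluoroacetyl group should give the diazoketone without diazomethane, which would add as a 1,3-dipole to this electron-poor alkene, and the E alkene keeps the enolate carbon away from the aryl ester carbonyl.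

Step 11
Reactants: 18 trimethylsilylacetylene
Product: 21 triisopropyl{[(trimethylsilyl)ethynyl]oxy}silane, via lithium trimethylsilylacetylide 19 (not isolated), via lithium 2-(trimethylsilyl)ethynolate 20 (not isolated)
Conditions: n-BuLi, THF, −78 °C; LiOOt-Bu (from t-BuOOH and LiHMDS, THF, −78 °C), −78 to 0 °C; TIPSOTf, −78 to 0 °C; pentane / aq. NaHCO3 work-up
Reagents that add atoms: tert-butyl hydroperoxide, CC(C)(C)OO; triisopropylsilyl trifluoromethanesulfonate, CC(C)[Si](C(C)C)(C(C)C)OS(=O)(=O)C(F)(F)F
Why: Electrophilic oxygenation of the lithium acetylide by the lithium peroxide gives the ynolate, and the bulky, hard silyl triflate should silylate it on oxygen because the carbon terminus is already shielded by SiMe3.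

Step 12
Reactants: 17 ArAB (E)-5-diazo-3-methyl-4-oxopent-2-enoate; 21 triisopropyl{[(trimethylsilyl)ethynyl]oxy}silane
Product: 26 3-C-trimethylsilyl 4-O-triisopropylsilyl tridepside (ArAB 2-hydroxy-6-methyl-4-(triisopropylsilyloxy)-3-(trimethylsilyl)benzoate), via vinylketene 22 (not isolated), via vinylcyclobutenone 23 (not isolated), via dienylketene 24 (not isolated), via cyclohexadienone 25 (not isolated)
Conditions: 21 (2.5 equiv), ClCH2CH2Cl (0.3 M), hν (450 W medium-pressure Hg lamp, Pyrex filter), rt; then 80 °C in the dark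
Reagents that add atoms: none
Why: Light expels N2 from 17 and the alkenyl carbon C6 shifts from the ketone carbon to the former diazo carbon (photo-Wolff rearrangement, C5–C6) to give vinylketene 22, whose ketene C2=C5 bond adds [2+2] to 21 (C2–C3 and C4–C5) to give cyclobutenone 23; 4π conrotatory opening of the C2–C5 bond then gives dienylketene 24, 6π closure forms C1–C2 (25) and enolisation gives phenol 26. The closest known reaction type is the Danheiser benzannulation of α,β-unsaturated α′-diazoketones with siloxyalkynes, which gives resorcinol monosilyl ethers. Ring C, the only ring made, closes by thermal 6π disrotatory electrocyclisation of 24 (the four-membered ring of 23 is transient), and the period at 80 °C should complete it. No stereocentre is set: the sp3 centres of 23 and 25 are erased by ring opening and tautomerisation, and the E alkene of 17 serves only to hold the aryl ester on the outside of the closing triene and away from the ketene, so that 2-pyranone formation should not compete. The step needs regiocontrol in the [2+2], which the polarised ynol ether supplies: its silylated carbon, β to oxygen, is the nucleophile that bonds to the ketene carbonyl carbon C2 and the siloxy carbon bonds to C5, so that OTIPS lands on C4 para to the ester and SiMe3 on C3. It also needs the diazoketone to be the chromophore that is excited, for which Pyrex-filtered light above 300 nm is chosen to limit photo-Fries reaction of the two aryl esters.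

Step 13
Reactants: 26 3-C-trimethylsilyl 4-O-triisopropylsilyl tridepside
Product: 27 4-O-triisopropylsilyl tridepside (ArAB 2-hydroxy-6-methyl-4-(triisopropylsilyloxy)benzoate)
Conditions: TFA (10 equiv), CH2Cl2, 0 °C to rt
Reagents that add atoms: none
Why: Electrophilic ipso-protodesilylation: C3 lies between two oxygen-bearing carbons and para to the methyl group, so protonation there is fast and loss of silicon follows, while the aryl TIPS ether and the aryl esters tolerate TFA.

Step 14
Reactants: 27 4-O-triisopropylsilyl tridepside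
Product: 28 target tridepside, methyl 4-({4-[(2,4-dihydroxy-6-methylbenzoyl)oxy]-2-methoxy-6-methylbenzoyl}oxy)-2-methoxy-6-methylbenzoate
Conditions: TBAF (1.1 equiv), AcOH (1.2 equiv), THF, 0 °C
Reagents that add atoms: none
Why: Fluoride cleavage of the aryl silyl ether; the acetic acid buffer keeps the liberated phenoxide from transacylating the depside esters.

**Compound list**

1 | methyl orsellinate (methyl 2,4-dihydroxy-6-methylbenzoate) | COC(=O)c1c(C)cc(O)cc1O | starting material
2 | methyl 4-(benzyloxy)-2-hydroxy-6-methylbenzoate | COC(=O)c1c(C)cc(OCc2ccccc2)cc1O | intermediate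
3 | methyl 4-(benzyloxy)-2-methoxy-6-methylbenzoate | COC(=O)c1c(C)cc(OCc2ccccc2)cc1OC | intermediate
4 | methyl 4-hydroxy-2-methoxy-6-methylbenzoate | COC(=O)c1c(C)cc(O)cc1OC | intermediate
5 | 4-(benzyloxy)-2-methoxy-6-methylbenzoic acid | OC(=O)c1c(C)cc(OCc2ccccc2)cc1OC | intermediate
6 | 4-(benzyloxy)-2-methoxy-6-methylbenzoic trifluoroacetic anhydride | O=C(OC(=O)C(F)(F)F)c1c(C)cc(OCc2ccccc2)cc1OC | intermediate
7 | methyl 4-{[4-(benzyloxy)-2-methoxy-6-methylbenzoyl]oxy}-2-methoxy-6-methylbenzoate | COC(=O)c1c(C)cc(OC(=O)c2c(C)cc(OCc3ccccc3)cc2OC)cc1OC | intermediate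
8 | A–B phenol, methyl 4-[(4-hydroxy-2-methoxy-6-methylbenzoyl)oxy]-2-methoxy-6-methylbenzoate | COC(=O)c1c(C)cc(OC(=O)c2c(C)cc(O)cc2OC)cc1OC | intermediate
9 | butane-2,3-dione | CC(=O)C(C)=O | starting material
10 | tert-butyl (triphenylphosphoranylidene)acetate | CC(C)(C)OC(=O)C=P(c1ccccc1)(c1ccccc1)c1ccccc1 | starting material
11 | tert-butyl (E)-3-methyl-4-oxopent-2-enoate | CC(=O)/C(C)=C/C(=O)OC(C)(C)C | intermediate
12 | (E)-3-methyl-4-oxopent-2-enoic acid | CC(=O)/C(C)=C/C(=O)O | intermediate
13 | O-[(E)-3-methyl-4-oxopent-2-enoyl]-N,N'-dicyclohexylisourea | CC(=O)/C(C)=C/C(=O)OC(=NC1CCCCC1)NC1CCCCC1 | intermediate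
14 | ArAB (E)-3-methyl-4-oxopent-2-enoate | CC(=O)/C(C)=C/C(=O)Oc1cc(C)c(C(=O)Oc2cc(C)c(C(=O)OC)c(OC)c2)c(OC)c1 | intermediate
15 | lithium enolate of 14 (ArAB (E)-4-lithiooxy-3-methylpenta-2,4-dienoate) | [Li]OC(=C)/C(C)=C/C(=O)Oc1cc(C)c(C(=O)Oc2cc(C)c(C(=O)OC)c(OC)c2)c(OC)c1 | intermediate
16 | ArAB (E)-7,7,7-trifluoro-3-methyl-4,6-dioxohept-2-enoate | O=C(CC(=O)C(F)(F)F)/C(C)=C/C(=O)Oc1cc(C)c(C(=O)Oc2cc(C)c(C(=O)OC)c(OC)c2)c(OC)c1 | intermediate
17 | ArAB (E)-5-diazo-3-methyl-4-oxopent-2-enoate | [N-]=[N+]=CC(=O)/C(C)=C/C(=O)Oc1cc(C)c(C(=O)Oc2cc(C)c(C(=O)OC)c(OC)c2)c(OC)c1 | intermediate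
18 | trimethylsilylacetylene | C#C[Si](C)(C)C | starting material
19 | lithium trimethylsilylacetylide | [Li]C#C[Si](C)(C)C | intermediate
20 | lithium 2-(trimethylsilyl)ethynolate | [Li]OC#C[Si](C)(C)C | intermediate
21 | triisopropyl{[(trimethylsilyl)ethynyl]oxy}silane | C[Si](C)(C)C#CO[Si](C(C)C)(C(C)C)C(C)C | intermediate
22 | vinylketene, ArAB (E)-3-methyl-5-oxopenta-2,4-dienoate | O=C=C/C(C)=C/C(=O)Oc1cc(C)c(C(=O)Oc2cc(C)c(C(=O)OC)c(OC)c2)c(OC)c1 | intermediate
23 | vinylcyclobutenone, ArAB (E)-3-[4-oxo-2-(triisopropylsilyloxy)-3-(trimethylsilyl)cyclobut-2-en-1-yl]but-2-enoate (racemic) | O=C4C([Si](C)(C)C)=C(O[Si](C(C)C)(C(C)C)C(C)C)C4/C(C)=C/C(=O)Oc1cc(C)c(C(=O)Oc2cc(C)c(C(=O)OC)c(OC)c2)c(OC)c1 | intermediate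
24 | dienylketene, ArAB (2E,4E)-3-methyl-7-oxo-5-(triisopropylsilyloxy)-6-(trimethylsilyl)hepta-2,4,6-trienoate (ketenyl carbon cis to the methyl-bearing carbon across the central alkene) | O=C=C([Si](C)(C)C)/C(O[Si](C(C)C)(C(C)C)C(C)C)=C\C(C)=C\C(=O)Oc1cc(C)c(C(=O)Oc2cc(C)c(C(=O)OC)c(OC)c2)c(OC)c1 | intermediate
25 | cyclohexadienone, ArAB 2-methyl-6-oxo-4-(triisopropylsilyloxy)-5-(trimethylsilyl)cyclohexa-2,4-diene-1-carboxylate (racemic) | O=C4C([Si](C)(C)C)=C(O[Si](C(C)C)(C(C)C)C(C)C)C=C(C)C4C(=O)Oc1cc(C)c(C(=O)Oc2cc(C)c(C(=O)OC)c(OC)c2)c(OC)c1 | intermediate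
26 | 3-C-trimethylsilyl 4-O-triisopropylsilyl tridepside, ArAB 2-hydroxy-6-methyl-4-(triisopropylsilyloxy)-3-(trimethylsilyl)benzoate | COC(=O)c1c(C)cc(OC(=O)c2c(C)cc(OC(=O)c3c(C)cc(O[Si](C(C)C)(C(C)C)C(C)C)c([Si](C)(C)C)c3O)cc2OC)cc1OC | intermediate
27 | 4-O-triisopropylsilyl tridepside, ArAB 2-hydroxy-6-methyl-4-(triisopropylsilyloxy)benzoate | COC(=O)c1c(C)cc(OC(=O)c2c(C)cc(OC(=O)c3c(C)cc(O[Si](C(C)C)(C(C)C)C(C)C)cc3O)cc2OC)cc1OC | intermediate
28 | methyl 4-({4-[(2,4-dihydroxy-6-methylbenzoyl)oxy]-2-methoxy-6-methylbenzoyl}oxy)-2-methoxy-6-methylbenzoate | COC(=O)c1c(C)cc(OC(=O)c2c(C)cc(OC(=O)c3c(C)cc(O)cc3O)cc2OC)cc1OC | target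

**Step count**

Total steps: 14. Longest linear sequence: 10 steps (steps 1, 2, 4, 5, 6, 9, 10, 12, 13, 14 from methyl orsellinate).

**Steps most likely to fail**

Step 12. The cascade may be diverted in several ways: photo-Fries cleavage of the aryl esters, photochemical E-to-Z isomerisation of the alkene followed by closure of the ketene onto the ester carbonyl, ketene dimerisation if the [2+2] with the hindered silylated alkyne terminus is slow, or incomplete 6π closure of the silyl-stabilised dienylketene. The fallback gives up the benzannulation and attaches a preformed ring C by classical depside esterification. It sets out from 1 and 8 and comes back to the route at 28. Methyl orsellinate 1 is benzylated on both hydroxyls (BnBr in excess, K2CO3, DMF, 80 °C) to methyl 2,4-bis(benzyloxy)-6-methylbenzoate F1, which is saponified (KOH, DMSO–H2O, 100 °C) to 2,4-bis(benzyloxy)-6-methylbenzoic acid F2. TFAA in toluene converts F2 into its mixed trifluoroacetic anhydride F3, which acylates phenol 8 to give the 2,4-di-O-benzyl tridepside F4. Hydrogenolysis (H2, Pd/C, EtOAc) then gives 28.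

Step 10. The lithium enolate may undergo Claisen or Michael reactions with the aryl ester and enone acceptor of a second molecule, or the activated aryl ester may be cleaved during the amine-mediated diazo transfer. The fallback installs the diazo group before the aryl ester is made. It sets out from 12 (and uses 8) and comes back at 17. Acid 12 is esterified with 2-(trimethylsilyl)ethanol (DCC, DMAP, through 13) to 2-(trimethylsilyl)ethyl (E)-3-methyl-4-oxopent-2-enoate F5. The same LiHMDS / CF3CO2CH2CF3 sequence gives 2-(trimethylsilyl)ethyl (E)-7,7,7-trifluoro-3-methyl-4,6-dioxohept-2-enoate F6, and MsN3 / Et3N converts this to 2-(trimethylsilyl)ethyl (E)-5-diazo-3-methyl-4-oxopent-2-enoate F7. TBAF in THF at 0 °C releases (E)-5-diazo-3-methyl-4-oxopent-2-enoic acid F8 after mildly acidic work-up. DCC / DMAP activates F8 as its O-acyl-N,N'-dicyclohexylisourea F9, which acylates phenol 8 to give 17.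

Step 11. Oxygen transfer to the weakly nucleophilic silylacetylide may be incomplete, the ynolate may be silylated on carbon to give a bis-silylketene, and the product may hydrolyse or undergo 1,3-silyl shift during isolation. The fallback makes the ynolate by deprotonation of a silylketene and not by acetylide oxidation. It sets out from commercial ethoxyethyne F10 in place of 18 and comes back at 20. Ethoxyethyne F10 is lithiated (n-BuLi, THF, −78 °C) and silylated with TMSCl to 1-ethoxy-2-(trimethylsilyl)ethyne F11. Heating F11 at 120 °C expels ethylene by a retro-ene reaction and gives (trimethylsilyl)ketene F12. n-BuLi in THF at −100 °C deprotonates F12 to ynolate 20, which is O-silylated with TIPSOTf as in step 11 to give 21.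

**Further compounds**

F1 | step 12 | methyl 2,4-bis(benzyloxy)-6-methylbenzoate | COC(=O)c1c(C)cc(OCc2ccccc2)cc1OCc1ccccc1
F2 | step 12 | 2,4-bis(benzyloxy)-6-methylbenzoic acid | OC(=O)c1c(C)cc(OCc2ccccc2)cc1OCc1ccccc1
F3 | step 12 | 2,4-bis(benzyloxy)-6-methylbenzoic trifluoroacetic anhydride | O=C(OC(=O)C(F)(F)F)c1c(C)cc(OCc2ccccc2)cc1OCc1ccccc1
F4 | step 12 | 2,4-di-O-benzyl tridepside, ArAB 2,4-bis(benzyloxy)-6-methylbenzoate | COC(=O)c1c(C)cc(OC(=O)c2c(C)cc(OC(=O)c3c(C)cc(OCc4ccccc4)cc3OCc3ccccc3)cc2OC)cc1OC
F5 | step 10 | 2-(trimethylsilyl)ethyl (E)-3-methyl-4-oxopent-2-enoate | CC(=O)/C(C)=C/C(=O)OCC[Si](C)(C)C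
F6 | step 10 | 2-(trimethylsilyl)ethyl (E)-7,7,7-trifluoro-3-methyl-4,6-dioxohept-2-enoate | O=C(CC(=O)C(F)(F)F)/C(C)=C/C(=O)OCC[Si](C)(C)C
F7 | step 10 | 2-(trimethylsilyl)ethyl (E)-5-diazo-3-methyl-4-oxopent-2-enoate | [N-]=[N+]=CC(=O)/C(C)=C/C(=O)OCC[Si](C)(C)C
F8 | step 10 | (E)-5-diazo-3-methyl-4-oxopent-2-enoic acid | [N-]=[N+]=CC(=O)/C(C)=C/C(=O)O
F9 | step 10 | O-[(E)-5-diazo-3-methyl-4-oxopent-2-enoyl]-N,N'-dicyclohexylisourea | [N-]=[N+]=CC(=O)/C(C)=C/C(=O)OC(=NC1CCCCC1)NC1CCCCC1
F10 | step 11 | ethoxyethyne | CCOC#C
F11 | step 11 | 1-ethoxy-2-(trimethylsilyl)ethyne | CCOC#C[Si](C)(C)C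
F12 | step 11 | (trimethylsilyl)ketene | C[Si](C)(C)C=C=O
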